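The route rests on disconnecting the dihydrofuran ring from the benzene ring at both junctions: the aryl ether bond O1–C7a and the bond C3–C3a. One operation forms both. Oxidative dearomatization of 5-bromo-2-methoxyphenol in the presence of an enantiopure β-hydroxy ester gives an o-quinone monoketal that carries the alcohol oxygen on the former methoxy carbon (C7a). The tethered ester enolate then adds to the neighbouring dienone carbon (C3a), and loss of methanol restores the arene. The step exploits the free C7 hydroxyl ortho to O1 on the benzene ring of the benzofuran, which serves as the dienone carbonyl and returns unprotected. The bromide at C5 later carries the acrylic acid.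

Key step: step 2

Remark: the target descriptor (2R,3S) is the 2,3-trans arrangement; the 3-ester intermediates with the same geometry are (2R,3R) because the priorities at C3 change. Compounds 1, 3 and 8 are taken as commercial.

Step 1
Reactants: 1 ethyl 3-(3,4-dimethoxyphenyl)-3-oxopropanoate
Product: 2 ethyl (3R)-3-(3,4-dimethoxyphenyl)-3-hydroxypropanoate
Conditions: RuCl[(R,R)-TsDPEN](p-cymene) (cat.), HCO2H/Et3N (5:2), 30 °C
Reagents that add atoms: none
Why: Noyori–Ikariya asymmetric transfer hydrogenation of the aryl ketone should deliver hydride to one carbonyl face through the CH/π-controlled six-membered transition state of the (R,R)-TsDPEN–Ru hydride, setting the carbinol carbon (the future C2) as R while the ester is untouched.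

Step 2
Reactants: 3 5-bromo-2-methoxyphenol; 2 ethyl (3R)-3-(3,4-dimethoxyphenyl)-3-hydroxypropanoate
Product: 6 ethyl (2R,3R)-5-bromo-2-(3,4-dimethoxyphenyl)-7-hydroxy-2,3-dihydro-1-benzofuran-3-carboxylate, via mixed o-quinone monoketal 4 (not isolated), via bicyclic potassium dienolate 5 (not isolated)
Conditions: 2 (3 equiv), PhI(OAc)2 (1.05 equiv), CH2Cl2, −20 → 0 °C (3 added slowly); then t-BuOK (5 equiv), THF, −40 → 0 °C; then EtOH, rt; aq. NH4Cl
Reagents that add atoms: none
Why: Proposed new method: PhI(OAc)2 oxidises phenol 3 to a phenoxenium equivalent that the hydroxyl of 2 should capture at the methoxy-bearing ortho carbon (future C7a), giving o-quinone monoketal 4 and the O1–C7a bond; t-BuOK then reversibly forms the ester enolate, whose α-carbon (C3) adds 1,6 to the dienone at the adjacent δ-carbon (C3a) to give dienolate 5, which ionises the exocyclic C7a–OMe bond and loses H-3a to rearomatise as the phenoxide of 6. The closest known reaction types are the hypervalent-iodine ketalisation of 2-methoxyphenols with alcohols to masked o-benzoquinones, the conjugate addition–rearomatisation of such monoketals with soft nucleophiles, and the intramolecular Michael closure of O-tethered cyclohexadienones. The dihydrofuran ring closes by a 5-exo-trig conjugate addition, whereas the ether bond comes from the intermolecular ketalisation. C2 keeps the R configuration of 2 because none of its bonds is broken, the new C3 centre is epimerisable (α to the ester) and should settle trans to the C2 aryl group under thermodynamic control in the ethoxide equilibration (which also returns any transesterified material to the ethyl ester), and the transient centres C7a and C3a vanish on aromatisation so both ketal epimers converge. The step needs alcohol attack at the methoxy carbon rather than acetate or para attack (oxocarbenium-stabilised position, non-nucleophilic solvent, excess 2; the bromine should slow dimerisation of 4), Michael closure faster than β-elimination of the ketal oxygen or 1,2-addition (intramolecular 5-exo attack on a strongly electrophilic dienone, the aldol being reversible), and loss of methoxide rather than of the ring oxygen (a ring-opened oxocarbenium can reclose, departed methanol does not return).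

Step 3
Reactants: 6 ethyl (2R,3R)-5-bromo-2-(3,4-dimethoxyphenyl)-7-hydroxy-2,3-dihydro-1-benzofuran-3-carboxylate
Product: 7 (2R,3S)-5-bromo-2-(3,4-dimethoxyphenyl)-3-(hydroxymethyl)-2,3-dihydro-1-benzofuran-7-ol
Conditions: LiBH4 (3 equiv), THF, 0 °C → rt; aq. NH4Cl
Reagents that add atoms: none
Why: Hydride reduction of the ester with LiBH4 should give the primary alcohol while the aryl bromide, the aryl ethers and the lithium phenoxide are inert, and both stereocentres are kept because these weakly basic conditions do not enolise C3.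

Step 4
Reactants: 7 (2R,3S)-5-bromo-2-(3,4-dimethoxyphenyl)-3-(hydroxymethyl)-2,3-dihydro-1-benzofuran-7-ol; 8 acrylic acid
Product: 9 (2E)-3-[(2R,3S)-2-(3,4-dimethoxyphenyl)-7-hydroxy-3-(hydroxymethyl)-2,3-dihydro-1-benzofuran-5-yl]prop-2-enoic acid
Conditions: Pd(OAc)2 (5 mol%), P(o-tol)3 (15 mol%), Et3N (4 equiv), DMF, 100 °C; acidic work-up
Reagents that add atoms: none
Why: Mizoroki–Heck coupling of the aryl bromide with acrylic acid (as its triethylammonium salt) should give the (E)-acrylic acid through syn-carbopalladation and syn-β-hydride elimination, tolerating the free phenol and alcohol and leaving both stereocentres untouched.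

Compound list
1 | ethyl 3-(3,4-dimethoxyphenyl)-3-oxopropanoate | CCOC(=O)CC(=O)c1ccc(OC)c(OC)c1 | starting material
2 | ethyl (3R)-3-(3,4-dimethoxyphenyl)-3-hydroxypropanoate | COc1ccc([C@H](O)CC(=O)OCC)cc1OC | intermediate
3 | 5-bromo-2-methoxyphenol | COc1ccc(Br)cc1O | starting material
4 | ethyl (3R)-3-[(4-bromo-1-methoxy-6-oxocyclohexa-2,4-dien-1-yl)oxy]-3-(3,4-dimethoxyphenyl)propanoate (both epimers at the ketal carbon) | CCOC(=O)C[C@@H](OC1(OC)C=CC(Br)=CC1=O)c1ccc(OC)c(OC)c1 | intermediate
5 | potassium salt of ethyl (2R)-5-bromo-2-(3,4-dimethoxyphenyl)-7a-methoxy-7-oxido-2,3,3a,7a-tetrahydro-1-benzofuran-3-carboxylate (cis-fused, epimers at C3) | CCOC(=O)C1[C@H](c2ccc(OC)c(OC)c2)OC2(OC)C([O-])=CC(Br)=CC12.[K+] | intermediate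
6 | ethyl (2R,3R)-5-bromo-2-(3,4-dimethoxyphenyl)-7-hydroxy-2,3-dihydro-1-benzofuran-3-carboxylate | COc1ccc([C@@H]2Oc3c(O)cc(Br)cc3[C@H]2C(=O)OCC)cc1OC | intermediate
7 | (2R,3S)-5-bromo-2-(3,4-dimethoxyphenyl)-3-(hydroxymethyl)-2,3-dihydro-1-benzofuran-7-ol | COc1ccc([C@@H]2Oc3c(O)cc(Br)cc3[C@H]2CO)cc1OC | intermediate
8 | acrylic acid | C=CC(=O)O | starting material
9 | (2E)-3-[(2R,3S)-2-(3,4-dimethoxyphenyl)-7-hydroxy-3-(hydroxymethyl)-2,3-dihydro-1-benzofuran-5-yl]prop-2-enoic acid | COc1ccc([C@@H]2Oc3c(O)cc(/C=C/C(=O)O)cc3[C@H]2CO)cc1OC | target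

Total step count: 4. Longest linear sequence: 4 steps (1 → 2 → 6 → 7 → 9).

Steps most likely to fail

1. Step 2 (key step). Several processes may go wrong:
   - the oxidised phenol may be captured by acetate or at the para carbon instead of by the hindered secondary alcohol;
   - monoketal 4 may dimerise;
   - the enolate may expel the ketal oxygen by β-elimination before it cyclises;
   - the rearomatisation may expel the ring oxygen instead of methoxide.

   The fallback uses known chemistry only, sets out from 2 and comes back to the route at 9. Silylation of 2 (TBSCl, imidazole, DMF) should give ethyl (3R)-3-[(tert-butyldimethylsilyl)oxy]-3-(3,4-dimethoxyphenyl)propanoate F1. Its zinc enolate (LiHMDS, THF, −78 °C; ZnCl2) is α-arylated under palladium catalysis (Pd(dba)2, P(t-Bu)3, rt) with the aryl bromide methyl 3-(benzyloxy)-5-bromo-4-fluorobenzoate F2, giving ethyl (3R)-2-[3-(benzyloxy)-2-fluoro-5-(methoxycarbonyl)phenyl]-3-[(tert-butyldimethylsilyl)oxy]-3-(3,4-dimethoxyphenyl)propanoate F3 as a mixture of epimers at the α-carbon. CsF in DMF (60 °C) removes the silyl group, and the alkoxide should close the ring by intramolecular SNAr on the fluoride para to the ester. Base equilibration at C3 then gives 3-ethyl 5-methyl (2R,3R)-7-(benzyloxy)-2-(3,4-dimethoxyphenyl)-2,3-dihydro-1-benzofuran-3,5-dicarboxylate F4. LiAlH4 (THF, 0 °C) reduces both esters to [(2R,3S)-7-(benzyloxy)-2-(3,4-dimethoxyphenyl)-2,3-dihydro-1-benzofuran-3,5-diyl]dimethanol F5. Hydrogenolysis (H2, Pd/C, EtOAc) frees (2R,3S)-2-(3,4-dimethoxyphenyl)-3,5-bis(hydroxymethyl)-2,3-dihydro-1-benzofuran-7-ol F6. MnO2 oxidises only the benzylic alcohol to (2R,3S)-2-(3,4-dimethoxyphenyl)-7-hydroxy-3-(hydroxymethyl)-2,3-dihydro-1-benzofuran-5-carbaldehyde F7. Knoevenagel–Doebner condensation with malonic acid (pyridine, cat. piperidine, 80 °C) gives 9.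

2. Step 4. Oxidative addition into the electron-rich aryl bromide may be slow, the catalyst may be deactivated by the phenoxide and carboxylate at the temperature needed, and acrylic acid may oligomerise. The fallback sets out from 7 and comes back at 9. Suzuki–Miyaura coupling of 7 with the vinyl boronate ethyl (2E)-3-(4,4,5,5-tetramethyl-1,3,2-dioxaborolan-2-yl)prop-2-enoate F8 (Pd(dppf)Cl2, K2CO3, dioxane/H2O, 80 °C) should give ethyl (2E)-3-[(2R,3S)-2-(3,4-dimethoxyphenyl)-7-hydroxy-3-(hydroxymethyl)-2,3-dihydro-1-benzofuran-5-yl]prop-2-enoate F9. Hydrolysis with LiOH (THF/H2O, rt) then gives 9.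

3. Step 3. Hydride transfer to the hindered ester of the lithium phenoxide may be sluggish, leaving time for base-induced β-elimination (opening of the O1–C2 bond) or epimerisation at C3. The fallback sets out from 6 and comes back at 7. Near-neutral ester cleavage with Me3SnOH (1,2-dichloroethane, 80 °C) should give (2R,3R)-5-bromo-2-(3,4-dimethoxyphenyl)-7-hydroxy-2,3-dihydro-1-benzofuran-3-carboxylic acid F10. The acid is then reduced with the electrophilic hydride BH3·SMe2 (THF, 0 °C → rt) to 7.

Further compounds
F1 | step 2 | ethyl (3R)-3-[(tert-butyldimethylsilyl)oxy]-3-(3,4-dimethoxyphenyl)propanoate | COc1ccc([C@H](O[Si](C)(C)C(C)(C)C)CC(=O)OCC)cc1OC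
F2 | step 2 | methyl 3-(benzyloxy)-5-bromo-4-fluorobenzoate | COC(=O)c1cc(Br)c(F)c(OCc2ccccc2)c1
F3 | step 2 | ethyl (3R)-2-[3-(benzyloxy)-2-fluoro-5-(methoxycarbonyl)phenyl]-3-[(tert-butyldimethylsilyl)oxy]-3-(3,4-dimethoxyphenyl)propanoate | CCOC(=O)C(c1cc(C(=O)OC)cc(OCc2ccccc2)c1F)[C@@H](O[Si](C)(C)C(C)(C)C)c1ccc(OC)c(OC)c1
F4 | step 2 | 3-ethyl 5-methyl (2R,3R)-7-(benzyloxy)-2-(3,4-dimethoxyphenyl)-2,3-dihydro-1-benzofuran-3,5-dicarboxylate | COc1ccc([C@@H]2Oc3c(OCc4ccccc4)cc(C(=O)OC)cc3[C@H]2C(=O)OCC)cc1OC
F5 | step 2 | [(2R,3S)-7-(benzyloxy)-2-(3,4-dimethoxyphenyl)-2,3-dihydro-1-benzofuran-3,5-diyl]dimethanol | COc1ccc([C@@H]2Oc3c(OCc4ccccc4)cc(CO)cc3[C@H]2CO)cc1OC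
F6 | step 2 | (2R,3S)-2-(3,4-dimethoxyphenyl)-3,5-bis(hydroxymethyl)-2,3-dihydro-1-benzofuran-7-ol | COc1ccc([C@@H]2Oc3c(O)cc(CO)cc3[C@H]2CO)cc1OC
F7 | step 2 | (2R,3S)-2-(3,4-dimethoxyphenyl)-7-hydroxy-3-(hydroxymethyl)-2,3-dihydro-1-benzofuran-5-carbaldehyde | COc1ccc([C@@H]2Oc3c(O)cc(C=O)cc3[C@H]2CO)cc1OC
F8 | step 4 | ethyl (2E)-3-(4,4,5,5-tetramethyl-1,3,2-dioxaborolan-2-yl)prop-2-enoate | CCOC(=O)/C=C/B1OC(C)(C)C(C)(C)O1
F9 | step 4 | ethyl (2E)-3-[(2R,3S)-2-(3,4-dimethoxyphenyl)-7-hydroxy-3-(hydroxymethyl)-2,3-dihydro-1-benzofuran-5-yl]prop-2-enoate | COc1ccc([C@@H]2Oc3c(O)cc(/C=C/C(=O)OCC)cc3[C@H]2CO)cc1OC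
F10 | step 3 | (2R,3R)-5-bromo-2-(3,4-dimethoxyphenyl)-7-hydroxy-2,3-dihydro-1-benzofuran-3-carboxylic acid | COc1ccc([C@@H]2Oc3c(O)cc(Br)cc3[C@H]2C(=O)O)cc1OC
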